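**Plan**

Retrosynthesis (benzofuran numbering; ring A is the benzene, ring B the dihydrofuran): first the two acyl–O bonds and the aldehyde oxidation level are removed. Next come the =CH2 and CH3 carbons of the C2 branch and the CH3 of the C5 side chain. The bonds C3a–C4 and C7a–C7 of ring A are cut last.
Enabling feature: O1, C7a, C3a, C3, C2 and the carbon on C2, with the C3 oxygen trans to the C2 branch, are the ring oxygen and the five carbons of 2-deoxy-D-ribono-1,4-lactone. The carbon substituent on C5 lies para to O1, which is where a 5-carboxy-2-pyrone delivers it.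
Forward: ring B comes from the sugar, and ring A is annulated onto its C3a–C7a edge with methyl coumalate (loss of CO2 and silanol). Then follow C2 branch to isopropenyl, C5 ester to methyl ketone, C3 isovalerate, carbinol, second ester, and allylic oxidation last.
Stereochemistry: C2 and C3 are C4 and C3 of 2-deoxy-D-ribose. The benzylic carbinol comes from catalyst-controlled transfer hydrogenation, and the acyl α-centre from (R)-2-methylbutanoic acid.

Key step: step 4

Assumption: (R)-2-methylbutanoic acid is bought as a single enantiomer; the transient ring-fusion and bridgehead centres of 6 and 7 are left undefined because they vanish in the same flask. TBS = tert-butyldimethylsilyl.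

Step 1
Reactants: 1 2-deoxy-D-ribose
Product: 2 2-deoxy-D-ribono-1,4-lactone, (4S,5R)-4-hydroxy-5-(hydroxymethyl)oxolan-2-one
Conditions: Br2, H2O, rt
Reagents that add atoms: none
Why: Bromine-water oxidation of an aldose takes the cyclic hemiacetal carbon to the aldonolactone level and the product settles as the five-membered 1,4-lactone, while the two carbinol stereocentres are not involved.

Step 2
Reactants: 2 2-deoxy-D-ribono-1,4-lactone
Product: 3 3,5-bis-O-TBS-2-deoxy-D-ribono-1,4-lactone
Conditions: TBSCl, imidazole, DMF, rt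
Reagents that add atoms: tert-butyldimethylsilyl chloride, CC(C)(C)[Si](C)(C)Cl
Why: Imidazole-promoted silylation with TBSCl protects the primary and the secondary hydroxyl alike, leaves the lactone alone and takes place at oxygen, so both stereocentres are retained.

Step 3
Reactants: 3 3,5-bis-O-TBS-2-deoxy-D-ribono-1,4-lactone
Product: 4 (2R,3S)-3,5-bis(TBS-oxy)-2-(TBS-oxymethyl)-2,3-dihydrofuran (TBS ketene acetal of 3)
Conditions: TBSCl, THF–DMPU, −78 °C, then LiN(iPr)2 (LDA) added slowly (internal quench), → −40 °C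
Reagents that add atoms: tert-butyldimethylsilyl chloride, CC(C)(C)[Si](C)(C)Cl
Why: Kinetic enolisation with an internal silyl quench traps the lactone enolate on oxygen as fast as it forms (the polar cosolvent favours O- over C-silylation), which leaves β-elimination of the C3 silyloxy group little time at −78 °C; the product is taken on crude after a cold, neutral work-up.

Step 4
Reactants: 4 TBS ketene acetal of 3; 5 methyl coumalate (methyl 2-oxo-2H-pyran-5-carboxylate)
Product: 8 methyl (2R,3S)-3-(TBS-oxy)-2-(TBS-oxymethyl)-2,3-dihydro-1-benzofuran-5-carboxylate, via bridged lactone 6 (not isolated), via dihydroarene 7 (not isolated)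
Conditions: 4 (1.3 equiv), toluene, 2,6-di-tert-butyl-4-methylpyridine (5 mol %), base-washed sealed tube, 60 → 110 °C
Reagents that add atoms: none
Why: The reaction is a polar, asynchronous inverse-electron-demand Diels–Alder addition in which the nucleophilic carbon C3a of 4 bonds to C6 of the pyrone (the terminus conjugated to both the ring carbonyl and the ester) and the acetal carbon C7a bonds to C3, giving the bridged lactone 6. Retro-[4+2] loss of CO2 from 6 gives the 3a,7a-dihydroarene 7, which aromatises by 1,2-elimination of tert-butyldimethylsilanol across C7a–C3a. The closest known reaction type is the Diels–Alder/decarboxylation/alcohol-elimination benzannulation of methyl coumalate with ketene acetals and enol ethers, which gives para-oxygenated benzoates; an endocyclic, lactone-derived silyl ketene acetal with an allylic silyloxy group is a new member of that substrate class. Ring A closes by intermolecular [4+2] annulation on the C3a–C7a edge of the intact ring B (bonds C3a–C4 and C7a–C7), and no stereocentre of 8 is made here, since the four transient centres of 6 are erased and C2 and C3 are spectators inherited from the sugar. The regiochemistry needed (ester carbon on C5, para to O1) follows from the polarity match just described. The chemoselectivity needed (breaking C7a–OSi, not C7a–O1 or the allylic C3–OSi bond) rests on the silanolate being the better nucleofuge, on O1 being the better donor toward the developing cation, on the cis relation of H-3a and the silyloxy group in the cis-fused 7, and on a strictly acid-free medium.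

Step 5
Reactants: 8 methyl (2R,3S)-3-(TBS-oxy)-2-(TBS-oxymethyl)-2,3-dihydro-1-benzofuran-5-carboxylate
Product: 9 methyl (2R,3S)-3-(TBS-oxy)-2-(hydroxymethyl)-2,3-dihydro-1-benzofuran-5-carboxylate
Conditions: HF·pyridine, pyridine, THF, 0 °C
Reagents that add atoms: none
Why: Pyridine-buffered HF discriminates between silyl ethers by steric access, so the primary TBS ether should fall well before the secondary benzylic one, a selectivity that is routine for 3',5'-bis-O-TBS-2'-deoxynucleosides, which carry the same ring.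

Step 6
Reactants: 9 methyl (2R,3S)-3-(TBS-oxy)-2-(hydroxymethyl)-2,3-dihydro-1-benzofuran-5-carboxylate
Product: 10 methyl (2S,3S)-3-(TBS-oxy)-2-formyl-2,3-dihydro-1-benzofuran-5-carboxylate
Conditions: Dess–Martin periodinane, pyridine, CH2Cl2, 0 °C → rt
Reagents that add atoms: none
Why: Dess–Martin oxidation works near neutrality and without a base able to enolise the product, as in the preparation of nucleoside 5'-aldehydes, so C2 should keep its configuration and the β-silyloxy group should stay; the change of descriptor at C2 is only a change of CIP priority and the aldehyde is used at once.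

Step 7
Reactants: 10 methyl (2S,3S)-3-(TBS-oxy)-2-formyl-2,3-dihydro-1-benzofuran-5-carboxylate
Product: 11 methyl (2R,3S)-3-(TBS-oxy)-2-(1-hydroxyethyl)-2,3-dihydro-1-benzofuran-5-carboxylate (both carbinol epimers)
Conditions: MeTi(OiPr)3, Et2O, −78 → −10 °C
Reagents that add atoms: methyltitanium triisopropoxide, C[Ti](OC(C)C)(OC(C)C)OC(C)C
Why: Carbonyl addition of a non-basic organotitanium reagent is selective for aldehydes over esters and does not deprotonate C2–H, and the new carbinol centre may form as a mixture because step 8 removes it.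

Step 8
Reactants: 11 methyl (2R,3S)-3-(TBS-oxy)-2-(1-hydroxyethyl)-2,3-dihydro-1-benzofuran-5-carboxylate
Product: 12 methyl (2S,3S)-2-acetyl-3-(TBS-oxy)-2,3-dihydro-1-benzofuran-5-carboxylate
Conditions: Dess–Martin periodinane, pyridine, CH2Cl2, 0 °C → rt
Reagents that add atoms: none
Why: A second Dess–Martin oxidation merges both carbinol epimers into one methyl ketone under the same non-enolising conditions.

Step 9
Reactants: 12 methyl (2S,3S)-2-acetyl-3-(TBS-oxy)-2,3-dihydro-1-benzofuran-5-carboxylate
Product: 13 methyl (2R,3S)-3-(TBS-oxy)-2-(prop-1-en-2-yl)-2,3-dihydro-1-benzofuran-5-carboxylate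
Conditions: Zn, CH2Br2, TiCl4 (reagent pre-aged in THF), CH2Cl2, 0 °C → rt
Reagents that add atoms: dibromomethane, BrCBr
Why: Takai–Lombardo methylenation uses a non-basic gem-dimetallic reagent that attacks ketones but not esters or silyl ethers and is the standard choice for easily enolised ketones, so neither epimerisation at C2 nor loss of silanol should compete.

Step 10
Reactants: 13 methyl (2R,3S)-3-(TBS-oxy)-2-(prop-1-en-2-yl)-2,3-dihydro-1-benzofuran-5-carboxylate
Product: 15 1-[(2R,3S)-3-(TBS-oxy)-2-(prop-1-en-2-yl)-2,3-dihydro-1-benzofuran-5-yl]ethanone, via Weinreb amide 14 (not isolated)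
Conditions: MeNH(OMe)·HCl, iPrMgCl, THF, −20 °C; then MeMgBr, −20 → 0 °C
Reagents that add atoms: methylmagnesium bromide, C[Mg]Br; N,O-dimethylhydroxylamine hydrochloride, CNOC.Cl (its atoms stay only in 14)
Why: The magnesium amide of N,O-dimethylhydroxylamine converts the aryl ester into the Weinreb amide, and in the same flask the Weinreb ketone synthesis with MeMgBr stops at the chelated tetrahedral adduct, which gives the methyl ketone only on work-up; alkene and silyl ether are inert.

Step 11
Reactants: 15 1-[(2R,3S)-3-(TBS-oxy)-2-(prop-1-en-2-yl)-2,3-dihydro-1-benzofuran-5-yl]ethanone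
Product: 16 1-[(2R,3S)-3-hydroxy-2-(prop-1-en-2-yl)-2,3-dihydro-1-benzofuran-5-yl]ethanone
Conditions: HF·pyridine, THF, 0 °C → rt
Reagents that add atoms: none
Why: Fluoride-driven desilylation in a mildly acidic medium avoids a free C3 alkoxide, and the para-acetyl group ties up the O1 lone pair so that the benzylic C3–O bond should not ionise; the reaction is at silicon and C3 is retained.

Step 12
Reactants: 16 1-[(2R,3S)-3-hydroxy-2-(prop-1-en-2-yl)-2,3-dihydro-1-benzofuran-5-yl]ethanone; 17 isovaleryl chloride (3-methylbutanoyl chloride)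
Product: 18 (2R,3S)-5-acetyl-2-(prop-1-en-2-yl)-2,3-dihydro-1-benzofuran-3-yl 3-methylbutanoate
Conditions: pyridine, DMAP (cat.), CH2Cl2, 0 °C
Reagents that add atoms: none
Why: DMAP-catalysed acylation with an acid chloride takes place at the hydroxyl oxygen, so C3 keeps its configuration, and pyridine takes up the HCl that could otherwise dehydrate ring B.

Step 13
Reactants: 18 (2R,3S)-5-acetyl-2-(prop-1-en-2-yl)-2,3-dihydro-1-benzofuran-3-yl 3-methylbutanoate
Product: 19 (2R,3S)-5-[(1R)-1-hydroxyethyl]-2-(prop-1-en-2-yl)-2,3-dihydro-1-benzofuran-3-yl 3-methylbutanoate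
Conditions: RuCl(p-cymene)[(R,R)-TsDPEN] (1 mol %), HCO2H–Et3N (5:2), 30 °C
Reagents that add atoms: none
Why: Noyori–Ikariya asymmetric transfer hydrogenation of aryl methyl ketones is catalyst-controlled, the (R,R)-TsDPEN complex giving (R)-1-arylethanols through its CH/π-organised six-membered transition state, formic acid makes the reduction irreversible for this electron-rich ketone, and isolated alkenes and esters are not reduced.

Step 14
Reactants: 19 (2R,3S)-5-[(1R)-1-hydroxyethyl]-2-(prop-1-en-2-yl)-2,3-dihydro-1-benzofuran-3-yl 3-methylbutanoate; 20 (R)-2-methylbutanoic acid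
Product: 21 (1R)-1-[(2R,3S)-3-(3-methylbutanoyloxy)-2-(prop-1-en-2-yl)-2,3-dihydro-1-benzofuran-5-yl]ethyl (2R)-2-methylbutanoate
Conditions: DCC, DMAP (cat.), CH2Cl2, 0 °C → rt
Reagents that add atoms: none
Why: Steglich esterification acylates the carbinol oxygen, so the acid-sensitive para-alkoxybenzylic centre is retained, and carbodiimide activation at or below room temperature with catalytic DMAP should leave the α-centre of the acid intact.

Step 15
Reactants: 21 (1R)-1-[(2R,3S)-3-(3-methylbutanoyloxy)-2-(prop-1-en-2-yl)-2,3-dihydro-1-benzofuran-5-yl]ethyl (2R)-2-methylbutanoate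
Product: 22 (1R)-1-[(2R,3S)-2-(3-hydroxyprop-1-en-2-yl)-3-(3-methylbutanoyloxy)-2,3-dihydro-1-benzofuran-5-yl]ethyl (2R)-2-methylbutanoate
Conditions: SeO2 (30 mol %), t-BuOOH, CH2Cl2, 0 °C → rt
Reagents that add atoms: tert-butyl hydroperoxide, CC(C)(C)OO (oxygen relayed through SeO2, O=[Se]=O)
Why: SeO2-catalysed allylic oxidation (Riley oxidation in its hydroperoxide-driven form: ene reaction, then [2,3]-sigmatropic shift) attacks the methyl group, since the only other allylic hydrogen, C2–H, is a hindered methine deactivated by O1, and at room temperature both benzylic esters should survive; any enal formed by over-oxidation is simply carried into step 16.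

Step 16
Reactants: 22 (1R)-1-[(2R,3S)-2-(3-hydroxyprop-1-en-2-yl)-3-(3-methylbutanoyloxy)-2,3-dihydro-1-benzofuran-5-yl]ethyl (2R)-2-methylbutanoate
Product: 23 CNP0154159.1, (1R)-1-[(2R,3S)-3-(3-methylbutanoyloxy)-2-(3-oxoprop-1-en-2-yl)-2,3-dihydro-1-benzofuran-5-yl]ethyl (2R)-2-methylbutanoate
Conditions: Dess–Martin periodinane, pyridine, CH2Cl2, 0 °C
Reagents that add atoms: none
Why: Dess–Martin oxidation of the primary allylic alcohol gives the α-substituted acrolein under buffered, non-acidic conditions that spare the two benzylic esters, and the product has no α-hydrogen through which it could isomerise.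

**Compound list**

1 | 2-deoxy-D-ribose, (3S,4R)-3,4,5-trihydroxypentanal | O=CC[C@H](O)[C@H](O)CO | starting material
2 | 2-deoxy-D-ribono-1,4-lactone, (4S,5R)-4-hydroxy-5-(hydroxymethyl)oxolan-2-one | OC[C@H]1OC(=O)C[C@@H]1O | intermediate
3 | 3,5-bis-O-TBS-2-deoxy-D-ribono-1,4-lactone | CC(C)(C)[Si](C)(C)OC[C@H]1OC(=O)C[C@@H]1O[Si](C)(C)C(C)(C)C | intermediate
4 | (2R,3S)-3,5-bis(TBS-oxy)-2-(TBS-oxymethyl)-2,3-dihydrofuran (TBS ketene acetal of 3) | CC(C)(C)[Si](C)(C)OC[C@H]1OC(O[Si](C)(C)C(C)(C)C)=C[C@@H]1O[Si](C)(C)C(C)(C)C | intermediate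
5 | methyl coumalate, methyl 2-oxo-2H-pyran-5-carboxylate | COC(=O)C1=COC(=O)C=C1 | starting material
6 | bridged lactone: 2-oxabicyclo[2.2.2]oct-5-en-3-one with CO2Me on the alkene carbon next to the O-bearing bridgehead; its saturated two-carbon bridge is the C7a–C3a bond of ring B (C7a carries O1 and OTBS); new centres undefined | O=C1OC2C(C(=O)OC)=CC1C3(O[Si](C)(C)C(C)(C)C)O[C@H](CO[Si](C)(C)C(C)(C)C)[C@@H](O[Si](C)(C)C(C)(C)C)C23 | intermediate
7 | methyl (2R,3S)-3,7a-bis(TBS-oxy)-2-(TBS-oxymethyl)-2,3,3a,7a-tetrahydro-1-benzofuran-5-carboxylate (cis-fused; C3a and C7a undefined) | COC(=O)C1=CC2[C@H](O[Si](C)(C)C(C)(C)C)[C@@H](CO[Si](C)(C)C(C)(C)C)OC2(O[Si](C)(C)C(C)(C)C)C=C1 | intermediate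
8 | methyl (2R,3S)-3-(TBS-oxy)-2-(TBS-oxymethyl)-2,3-dihydro-1-benzofuran-5-carboxylate | CC(C)(C)[Si](C)(C)OC[C@H]1Oc2ccc(C(=O)OC)cc2[C@@H]1O[Si](C)(C)C(C)(C)C | intermediate
9 | methyl (2R,3S)-3-(TBS-oxy)-2-(hydroxymethyl)-2,3-dihydro-1-benzofuran-5-carboxylate | OC[C@H]1Oc2ccc(C(=O)OC)cc2[C@@H]1O[Si](C)(C)C(C)(C)C | intermediate
10 | methyl (2S,3S)-3-(TBS-oxy)-2-formyl-2,3-dihydro-1-benzofuran-5-carboxylate | O=C[C@H]1Oc2ccc(C(=O)OC)cc2[C@@H]1O[Si](C)(C)C(C)(C)C | intermediate
11 | methyl (2R,3S)-3-(TBS-oxy)-2-(1-hydroxyethyl)-2,3-dihydro-1-benzofuran-5-carboxylate (both carbinol epimers) | CC(O)[C@H]1Oc2ccc(C(=O)OC)cc2[C@@H]1O[Si](C)(C)C(C)(C)C | intermediate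
12 | methyl (2S,3S)-2-acetyl-3-(TBS-oxy)-2,3-dihydro-1-benzofuran-5-carboxylate | CC(=O)[C@H]1Oc2ccc(C(=O)OC)cc2[C@@H]1O[Si](C)(C)C(C)(C)C | intermediate
13 | methyl (2R,3S)-3-(TBS-oxy)-2-(prop-1-en-2-yl)-2,3-dihydro-1-benzofuran-5-carboxylate | C=C(C)[C@H]1Oc2ccc(C(=O)OC)cc2[C@@H]1O[Si](C)(C)C(C)(C)C | intermediate
14 | (2R,3S)-3-(TBS-oxy)-N-methoxy-N-methyl-2-(prop-1-en-2-yl)-2,3-dihydro-1-benzofuran-5-carboxamide | C=C(C)[C@H]1Oc2ccc(C(=O)N(C)OC)cc2[C@@H]1O[Si](C)(C)C(C)(C)C | intermediate
15 | 1-[(2R,3S)-3-(TBS-oxy)-2-(prop-1-en-2-yl)-2,3-dihydro-1-benzofuran-5-yl]ethanone | C=C(C)[C@H]1Oc2ccc(C(C)=O)cc2[C@@H]1O[Si](C)(C)C(C)(C)C | intermediate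
16 | 1-[(2R,3S)-3-hydroxy-2-(prop-1-en-2-yl)-2,3-dihydro-1-benzofuran-5-yl]ethanone | C=C(C)[C@H]1Oc2ccc(C(C)=O)cc2[C@@H]1O | intermediate
17 | isovaleryl chloride | CC(C)CC(=O)Cl | starting material
18 | (2R,3S)-5-acetyl-2-(prop-1-en-2-yl)-2,3-dihydro-1-benzofuran-3-yl 3-methylbutanoate | C=C(C)[C@H]1Oc2ccc(C(C)=O)cc2[C@@H]1OC(=O)CC(C)C | intermediate
19 | (2R,3S)-5-[(1R)-1-hydroxyethyl]-2-(prop-1-en-2-yl)-2,3-dihydro-1-benzofuran-3-yl 3-methylbutanoate | C=C(C)[C@H]1Oc2ccc([C@@H](C)O)cc2[C@@H]1OC(=O)CC(C)C | intermediate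
20 | (R)-2-methylbutanoic acid | OC(=O)[C@H](C)CC | starting material
21 | (1R)-1-[(2R,3S)-3-(3-methylbutanoyloxy)-2-(prop-1-en-2-yl)-2,3-dihydro-1-benzofuran-5-yl]ethyl (2R)-2-methylbutanoate | C=C(C)[C@H]1Oc2ccc([C@@H](C)OC(=O)[C@H](C)CC)cc2[C@@H]1OC(=O)CC(C)C | intermediate
22 | (1R)-1-[(2R,3S)-2-(3-hydroxyprop-1-en-2-yl)-3-(3-methylbutanoyloxy)-2,3-dihydro-1-benzofuran-5-yl]ethyl (2R)-2-methylbutanoate | C=C(CO)[C@H]1Oc2ccc([C@@H](C)OC(=O)[C@H](C)CC)cc2[C@@H]1OC(=O)CC(C)C | intermediate
23 | CNP0154159.1, (1R)-1-[(2R,3S)-3-(3-methylbutanoyloxy)-2-(3-oxoprop-1-en-2-yl)-2,3-dihydro-1-benzofuran-5-yl]ethyl (2R)-2-methylbutanoate | C=C(C=O)[C@H]1Oc2ccc([C@@H](C)OC(=O)[C@H](C)CC)cc2[C@@H]1OC(=O)CC(C)C | target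

Total step count: 16. Longest linear sequence: 16 steps (1 to 23); 5, 17 and 20 are bought and enter directly.

**Steps most likely to fail**

**Step 4 (annulation of ring A).** Four things may go wrong.
- The cycloaddition may be too slow at the trisubstituted double bond, which is flanked by bulky silyl groups.
- Long heating may ionise the allylic C3–O bond and aromatise ring B to a furan.
- The released silanol may protonate unreacted dienophile.
- The dihydroarene may aromatise by breaking C7a–O1, which opens ring B.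

The fallback replaces the exocyclic oxygen leaving group by sulfur and sets out from 3. Thionation with Lawesson's reagent (toluene, 90 °C) should give the thionolactone F1. Its thioenolate (LiN(SiMe3)2, THF, −78 °C) is far less basic than the lactone enolate, and it is S-methylated with MeI to the S-methyl ketene O,S-acetal F2. Heating F2 with 5 in toluene under a nitrogen sweep forms the same two ring A bonds. C7a then carries methanethiolate, a much better nucleofuge than either alkoxide, so aromatisation should keep ring B. The sequence comes back to the route at 8.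

**Step 3 (silyl ketene acetal).** β-Elimination of silanolate from the lithium enolate may outrun the silyl trap, and C-silylation may compete with O-silylation.

The fallback ties O3 and O5 of the sugar into one ring and sets out from 2.
- tBu2Si(OTf)2 and 2,6-lutidine in DMF at 0 °C should give the 3,5-O-(di-tert-butylsilanediyl) lactone F3. Its trans-fused six-membered ring holds the C3–O bond pseudo-equatorial, close to the nodal plane of the enolate, so elimination loses its orbital overlap.
- Enolisation and silylation as in step 3 give its TBS ketene acetal F4, which is also less shielded.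
- Cycloaddition with 5 as in step 4 gives the silylene-bridged dihydrobenzofuran ester F5.
- HF·pyridine at 0 °C then frees the diol F6.
- TBSCl and imidazole in DMF bring the material back to the route at 8.

**Step 9 (methylenation of the β-silyloxy ketone; the same threat runs through steps 6 to 8).** Enolisation toward C2, helped by the Lewis-acidic zinc and titanium salts, may be followed by loss of silanol with aromatisation of ring B, or by epimerisation at C2.

The fallback avoids any aldehyde or ketone on C2 and sets out from 9.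
- TEMPO (cat.) and PhI(OAc)2 in MeCN–H2O should give the C2 carboxylic acid F7.
- N-Hydroxyphthalimide, N,N'-diisopropylcarbodiimide and catalytic DMAP convert it into the N-hydroxyphthalimide ester F8.
- Nickel-catalysed decarboxylative alkenylation (Ni(acac)2, 2,2'-bipyridine, isopropenylzinc chloride made from isopropenylmagnesium bromide and ZnCl2, THF–DMF, rt) replaces the carboxyl carbon by the isopropenyl group.
- The planar C2 radical should be captured anti to the C3 silyloxy group, which restores the trans (2R,3S) arrangement.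

The sequence comes back to the route at 13.

**Further compounds**

F1 | step 4 | (4S,5R)-4-(TBS-oxy)-5-(TBS-oxymethyl)oxolane-2-thione | CC(C)(C)[Si](C)(C)OC[C@H]1OC(=S)C[C@@H]1O[Si](C)(C)C(C)(C)C
F2 | step 4 | (2R,3S)-3-(TBS-oxy)-2-(TBS-oxymethyl)-5-(methylsulfanyl)-2,3-dihydrofuran | CC(C)(C)[Si](C)(C)OC[C@H]1OC(SC)=C[C@@H]1O[Si](C)(C)C(C)(C)C
F3 | step 3 | 3,5-O-(di-tert-butylsilanediyl)-2-deoxy-D-ribono-1,4-lactone | CC(C)(C)[Si]1(C(C)(C)C)OC[C@H]2OC(=O)C[C@@H]2O1
F4 | step 3 | TBS ketene acetal of F3 | CC(C)(C)[Si]1(C(C)(C)C)OC[C@H]2OC(O[Si](C)(C)C(C)(C)C)=C[C@@H]2O1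
F5 | step 3 | methyl (2R,3S)-2,3-dihydro-1-benzofuran-5-carboxylate whose C3–O and C2–CH2–O are bridged by Si(tBu)2 | CC(C)(C)[Si]1(C(C)(C)C)OC[C@H]2Oc3ccc(C(=O)OC)cc3[C@@H]2O1
F6 | step 3 | methyl (2R,3S)-3-hydroxy-2-(hydroxymethyl)-2,3-dihydro-1-benzofuran-5-carboxylate | OC[C@H]1Oc2ccc(C(=O)OC)cc2[C@@H]1O
F7 | step 9 | (2S,3S)-3-(TBS-oxy)-5-(methoxycarbonyl)-2,3-dihydro-1-benzofuran-2-carboxylic acid | OC(=O)[C@H]1Oc2ccc(C(=O)OC)cc2[C@@H]1O[Si](C)(C)C(C)(C)C
F8 | step 9 | N-hydroxyphthalimide ester of F7 | O=C(ON1C(=O)c2ccccc2C1=O)[C@H]1Oc2ccc(C(=O)OC)cc2[C@@H]1O[Si](C)(C)C(C)(C)C
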